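## Structural features

The target is an achiral, linear oligomer of eleven benzene rings (A to K) joined by ten diaryl ether oxygens and carrying 28 free phenolic hydroxyls. It has no stereocentre, no ring other than the benzenes and no carbon–carbon bond between rings. Ring A is a 2,4,6-trihydroxyphenoxy end group and ring K a 3,4,5-trihydroxyphenoxy end group. Rings B, D, F, H and J are 1,3-dihydroxybenzenes with ether oxygens on C2 (between the two hydroxyls) and on C5 (between two C–H positions); rings C, E, G and I are 3,4,5-trihydroxybenzenes with ether oxygens on the adjacent carbons C1 and C2. The rings follow one direction only: C2 of each dihydroxy ring is bound through oxygen to C1 of the next trihydroxy ring, whose C2 is bound to C5 of the following dihydroxy ring, so B–C, D–E, F–G and H–I are the same two-ring unit. The ether bonds are robust, but the free polyphenol, above all the five rings with three adjacent hydroxyls, is oxidised easily by air (fastest in base) and must be set free last. The real difficulty is that every ether carbon sits on an electron-rich ring, most with two ortho substituents, so both SNAr and copper coupling are reluctant, and the order of nearly identical rings must be kept in register. The key step uses ring F: C2 is flanked by the hydroxyls on C1 and C3 while C5 is meta to both, so two formyl groups in place of these hydroxyls make C2 alone electrophilic enough for SNAr and leave C5 to a copper-catalysed coupling.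

## Logic of the disconnections

31 back to 30. The 26 O–CH3 bonds are cut. The oxidation-prone polyphenol then exists only in the last flask and every earlier compound is a stable, chromatographable ether. The forward step must be an exhaustive Lewis-acid dealkylation that spares the ten diaryl ether bonds.

30 back to 28. The two C–OH bonds on C1 and C3 of ring F are traced back to C–CHO bonds. The formyl groups are what make the central union possible. The forward step needs aryl migration twice in a peracid oxidation of 28, followed by formate cleavage.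

28 back to 23, 26 and 11. Both ether bonds of ring F are cut: C2(F)–O to ring G and C5(F)–O to ring E. This splits the molecule at its centre into two pentamers of equal size and a six-carbon linchpin. The forward step must deliver 23 to the C–F carbon and 11 to the C–Br carbon, in that order and without crossover.

26 back to 25 and 24. The two formyl groups are traced back to gem-dibromomethyl groups and then to methyl groups. This reaches a purchasable arene in two operations. The hydrolysis must avoid any basic nucleophile, because the fluoride becomes labile once the formyl groups appear.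

11 back to 9, then to 8 and 4. The hydroxyl on ring E is traced to a formyl group, then the C2(C)–O–C5(D) ether is cut. Compound 4 brings rings D and E already joined, with a bromide for this bond and an aldehyde as the latent next hydroxyl. The forward demand is copper arylation of a doubly ortho-substituted phenol.

8 back to 6, then to 5 and 4. The same two operations are applied one unit earlier: formyl for the ring C hydroxyl, then the C1(A)–O–C5(B) ether is cut. A second copy of 4 supplies rings B and C, so one building block serves twice in this half.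

23 back to 22, then to 19 and 21. The ring G hydroxyl is traced to its benzyl ether, then the C2(I)–O–C5(J) ether is cut. Compound 21 caps the chain with rings J and K. The benzyl group must survive peracid, base and copper, and fall cleanly by hydrogenolysis.

19 back to 17, then to 16 and 4. Formyl stands for the ring I hydroxyl, then the C2(G)–O–C5(H) ether is cut. A third copy of 4 supplies rings H and I. Compound 16 carries the one differentiated oxygen of the whole route.

4 back to 2 and 3, and 2 back to 1. The C2–O–C1 ether between a dihydroxy-type and a trihydroxy-type ring is cut. The formyl group that later becomes the hydroxyl also activates the fluoride for SNAr, and the bromide of 3 is untouched because no metal is present. Compound 2 comes from 1 by forming one C–CHO bond at the only available ring position.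

16 back to 14, 13 and 12. The phenol oxygen is traced to a formyl group, the C–CHO bond is cut, and the O–benzyl bond is cut. Each step has only one possible regiochemical outcome because the two free positions of 13 are equivalent.

21 back to 3 and 20. The C2(J)–O–C1(K) ether is cut. An oxidative copper coupling of a phenol with a boronic acid is needed because it must leave the aryl bromide of 3 intact.

## Other disconnections considered

Alternative 1: Ring C is built from a four-membered ring instead of being brought in as an aromatic block. The cut goes through ring C, at the bond between the carbon that ends up with the free hydroxyl and the neighbouring aryloxy-bearing carbon, and behind it back to dimethyl squarate A1. In the forward sense a (Z)-2-aryloxyvinyl anion that already carries rings A and B adds to A1, the tertiary alcohol is methylated to the racemic cyclobutenone A2, and heating opens A2 to a dienylketene that closes by 6π electrocyclisation and tautomerises to the trimer phenol A3, the same compound as 8.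
- In favour: the oxygenation pattern is written into the ring by construction (three methoxy groups from the squarate, only the ketene oxygen free, exactly where the next ether is needed), and the step is neutral and thermal.
- Against: the (Z)-vinyl anion is needed because the (E) isomer would lose aryloxide, yet the (Z) geometry puts the aryloxy group on the inside of the closing triene and should slow the ring closure. Only one of the four pentaoxygenated rings is made per pass, and each repeat would need a new vinyl ether on a larger, more hindered phenol.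
- Comparison: on structure both plans reach the same trimer phenol; the chosen plan does so in four steps (steps 1 to 4) through 4, which is reused for rings D–E and H–I. On mechanism the alternative is the better: the regiochemistry is fixed by an intramolecular pericyclic event, and neither peracid nor copper touches ring A. On step economy it is about equal for one ring and worse over the whole target, and it does not address the union of the two halves.

Alternative 2: Twenty aryl C–OH bonds are traced back at once to C–CHO bonds. The forward step is a single peracid oxidation of the icosaformyl undecamer A4, with aryl migration at each formyl group and formate cleavage, to the icosaphenol A5, which still holds eight methyl ethers.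
- In favour: in A4 every C2 of rings A-type and B, D, F, H, J lies between two formyl groups and every C2 of rings C, E, G, I has one ortho and one para formyl group, so all ten ether bonds could in principle be made by SNAr without copper. Only eight methyl ethers would remain for the final dealkylation instead of 26, which is a clear advantage.
- Against: twenty oxidations must all take the aryl-migration path on one molecule, and a small leak per site (hydride migration to a carboxylic acid, or an unreacted formyl group) multiplies into a mixture of near-identical polyphenols. Each ring starts with two acceptor groups, so the migratory aptitude is lowest at the start. Aryloxy groups flanked by formyl groups are leaving groups, so the ring sequence could scramble during the assembly of A4. A5 is already air-sensitive and must still survive a deprotection.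
- Comparison: the chosen plan uses the same transformation but on one or two formyl groups at a time (steps 4, 6, 9, 11 and 18), each followed by purification. The alternative equals it in convergence and could be shorter if A4 can be assembled; it is weaker in fidelity.

Alternative 3: The two halves are joined by building ring F itself, cutting two C–C bonds of that ring. In the forward sense the ethynyl ether A6 (the ethynyl ether of 11) is heated with the racemic 4-aryloxy-3-ethoxycyclobutenone A7 (aryl is ring G of 23). A7 opens to a vinylketene, which adds [2+2] to the ynol ether; the new cyclobutenone opens and the dienylketene closes and tautomerises (Danheiser benzannulation) to undecamer A8, whose ring F carries one free hydroxyl and one ethoxy group.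
- In favour: the union is neutral and thermal, the regiochemistry follows from the polarity of ketene and ynol ether, no copper coupling of a very hindered phenol is needed at the largest stage, and no oxidation is needed afterwards. A8 needs only the global dealkylation, one step fewer after the key step than the chosen plan, which is a point for the alternative.
- Against: both partners are harder to make than 11 and 23. An aryl ethynyl ether of a doubly ortho-substituted phenol is prone to hydration and polymerisation at the temperature at which the cyclobutenone opens. A cyclobutenone with an aryloxy group on its sp3 carbon has no simple entry. A bimolecular [2+2] between two pentamer-sized partners must also compete with ketene dimerisation.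
- Comparison: the chosen plan uses 11 and 23 as they are and a linchpin two steps from a purchasable arene, with two well-established bond-forming reaction types. The alternative's pericyclic cascade is mechanistically more self-contained but rests on two uncertain precursors; about four extra steps before the union would be spent to save one after it.

Key step: step 17

Assumption: 1, 3, 5, 12, 20 and 24 are taken as purchasable. Of the 28 hydroxyls of the target, 26 travel as methyl ethers and two as the formyl groups of ring F; the one hydroxyl that must be free for the key step (ring G) travels as a benzyl ether. The structures of 11, 23, 26 and 28 were checked ring by ring against the target and agree with it.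

## Route

Step 1
Reactants: 1 fluoroarene (5-fluoro-1,2,3-trimethoxybenzene)
Product: 2 fluoro aldehyde (6-fluoro-2,3,4-trimethoxybenzaldehyde)
Conditions: POCl3, DMF, 0 → 80 °C; then H2O
Reagents that add atoms: N,N-dimethylformamide CN(C)C=O (formyl carbon); water O (formyl oxygen)
Why: Vilsmeier–Haack formylation; the two free ring positions are equivalent and each is ortho and para to methoxy groups, so only one aldehyde can form.

Step 2
Reactants: 2 fluoro aldehyde (6-fluoro-2,3,4-trimethoxybenzaldehyde); 3 bromophenol (4-bromo-2,6-dimethoxyphenol)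
Product: 4 bromo aldehyde dimer (6-(4-bromo-2,6-dimethoxyphenoxy)-2,3,4-trimethoxybenzaldehyde)
Conditions: Cs2CO3, DMSO, 110 °C, Ar
Reagents that add atoms: none
Why: SNAr: the phenoxide of 3 adds at the C–F carbon of 2, the charge is taken up by the ortho formyl group and fluoride leaves; the para methoxy group slows the addition, hence Cs2CO3 in hot DMSO. The aryl bromide is inert because no transition metal is present.

Step 3
Reactants: 5 ring A phenol (2,4,6-trimethoxyphenol); 4 bromo aldehyde dimer
Product: 6 rings A–C trimer aldehyde (6-[2,6-dimethoxy-4-(2,4,6-trimethoxyphenoxy)phenoxy]-2,3,4-trimethoxybenzaldehyde)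
Conditions: CuI (10 mol%), picolinic acid (20 mol%), K3PO4, DMSO, 100 °C, Ar
Reagents that add atoms: none
Why: Ullmann-type etherification; CuI with picolinic acid is a known system for arylating ortho,ortho-disubstituted phenols with aryl bromides. The bromide of 4 has two hydrogen neighbours and the non-enolisable aldehyde is a spectator.

Step 4
Reactants: 6 rings A–C trimer aldehyde
Product: 8 rings A–C trimer phenol (6-[2,6-dimethoxy-4-(2,4,6-trimethoxyphenoxy)phenoxy]-2,3,4-trimethoxyphenol), via rings A–C trimer formate 7 (not isolated)
Conditions: mCPBA, CH2Cl2, 0 °C → rt; aq. Na2S2O3/NaHCO3 wash; then K2CO3 (cat.), MeOH, rt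
Reagents that add atoms: m-chloroperbenzoic acid OOC(=O)c1cccc(Cl)c1 (one oxygen)
Why: Baeyer–Villiger (Dakin-type) oxidation; the aryl group, made electron-rich by its two ortho oxygen substituents, migrates in preference to hydride to give formate 7, which base-catalysed methanolysis cleaves.

Step 5
Reactants: 8 rings A–C trimer phenol; 4 bromo aldehyde dimer
Product: 9 rings A–E pentamer aldehyde (formyl on ring E next to the D–E ether carbon; thirteen methoxy groups)
Conditions: CuI (10 mol%), picolinic acid (20 mol%), K3PO4, DMSO, 100 °C, Ar
Reagents that add atoms: none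
Why: Ullmann-type etherification as in step 3; the phenol of 8 is flanked by an aryloxy and a methoxy group, so the hindered-phenol catalyst system is kept and the reaction time extended.

Step 6
Reactants: 9 rings A–E pentamer aldehyde
Product: 11 rings A–E pentamer phenol (hydroxyl on ring E next to the D–E ether carbon), via rings A–E pentamer formate 10 (not isolated)
Conditions: mCPBA, CH2Cl2, 0 °C → rt; aq. Na2S2O3/NaHCO3 wash; then K2CO3 (cat.), MeOH, rt
Reagents that add atoms: m-chloroperbenzoic acid OOC(=O)c1cccc(Cl)c1 (one oxygen)
Why: Baeyer–Villiger oxidation with aryl migration as in step 4; the formyl group sits between an aryloxy and a methoxy group. Only a slight excess of peracid at 0 °C is used so that ring A is spared.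

Step 7
Reactants: 12 ring K phenol (3,4,5-trimethoxyphenol)
Product: 13 benzyl ether (5-(benzyloxy)-1,2,3-trimethoxybenzene)
Conditions: BnBr, K2CO3, DMF, rt
Reagents that add atoms: benzyl bromide BrCc1ccccc1
Why: Williamson ether synthesis; the phenoxide of 12 displaces bromide from the benzylic carbon (SN2). The benzyl group marks the later free hydroxyl of ring G.

Step 8
Reactants: 13 benzyl ether
Product: 14 benzyloxy aldehyde (6-(benzyloxy)-2,3,4-trimethoxybenzaldehyde)
Conditions: POCl3, DMF, 0 → 60 °C; then H2O
Reagents that add atoms: N,N-dimethylformamide CN(C)C=O (formyl carbon); water O (formyl oxygen)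
Why: Vilsmeier–Haack formylation; both free positions of 13 are equivalent and lie between two oxygen substituents, so one aldehyde is expected, and the benzyl ether is stable to the chloroiminium reagent.

Step 9
Reactants: 14 benzyloxy aldehyde
Product: 16 ring G phenol (6-(benzyloxy)-2,3,4-trimethoxyphenol), via ring G formate 15 (not isolated)
Conditions: mCPBA, CH2Cl2, 0 °C → rt; aq. Na2S2O3/NaHCO3 wash; then K2CO3 (cat.), MeOH, rt
Reagents that add atoms: m-chloroperbenzoic acid OOC(=O)c1cccc(Cl)c1 (one oxygen)
Why: Baeyer–Villiger oxidation of a 2,6-dialkoxybenzaldehyde with aryl migration; the benzyl ether is inert to peracid and formate 15 is cleaved by methanolysis.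

Step 10
Reactants: 16 ring G phenol; 4 bromo aldehyde dimer
Product: 17 rings G–I trimer aldehyde (6-{4-[6-(benzyloxy)-2,3,4-trimethoxyphenoxy]-2,6-dimethoxyphenoxy}-2,3,4-trimethoxybenzaldehyde)
Conditions: CuI (10 mol%), picolinic acid (20 mol%), K3PO4, DMSO, 100 °C, Ar
Reagents that add atoms: none
Why: Ullmann-type etherification of the doubly ortho-substituted phenol 16 with the unhindered bromide of 4, as in step 3; benzyl ether and aldehyde are spectators.

Step 11
Reactants: 17 rings G–I trimer aldehyde
Product: 19 rings G–I trimer phenol (6-{4-[6-(benzyloxy)-2,3,4-trimethoxyphenoxy]-2,6-dimethoxyphenoxy}-2,3,4-trimethoxyphenol), via rings G–I trimer formate 18 (not isolated)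
Conditions: mCPBA, CH2Cl2, 0 °C → rt; aq. Na2S2O3/NaHCO3 wash; then K2CO3 (cat.), MeOH, rt
Reagents that add atoms: m-chloroperbenzoic acid OOC(=O)c1cccc(Cl)c1 (one oxygen)
Why: Baeyer–Villiger oxidation with aryl migration as in step 4; the benzyl ether on ring G is not affected.

Step 12
Reactants: 3 bromophenol (4-bromo-2,6-dimethoxyphenol); 20 boronic acid ((3,4,5-trimethoxyphenyl)boronic acid)
Product: 21 rings J–K bromide (5-(4-bromo-2,6-dimethoxyphenoxy)-1,2,3-trimethoxybenzene)
Conditions: Cu(OAc)2 (1 equiv), pyridine, 4 Å MS, CH2Cl2, air, rt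
Reagents that add atoms: none
Why: Chan–Lam oxidative coupling; the aryl group passes from boron to divalent copper, the phenoxide binds, and C–O reductive elimination follows, with air returning the copper to the divalent state. The reaction runs at room temperature, accepts ortho,ortho-disubstituted phenols and leaves the aryl bromide intact.

Step 13
Reactants: 19 rings G–I trimer phenol; 21 rings J–K bromide
Product: 22 rings G–K pentamer benzyl ether (benzyloxy on ring G next to the G–H ether carbon; thirteen methoxy groups)
Conditions: CuI (10 mol%), picolinic acid (20 mol%), K3PO4, DMSO, 100 °C, Ar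
Reagents that add atoms: none
Why: Ullmann-type etherification as in step 5; the bromide of 21 has two hydrogen neighbours, and the only free hydroxyl in either partner is the one on ring I.

Step 14
Reactants: 22 rings G–K pentamer benzyl ether
Product: 23 rings G–K pentamer phenol (hydroxyl on ring G next to the G–H ether carbon)
Conditions: H2 (1 atm), 10% Pd/C, EtOAc–MeOH, rt
Reagents that add atoms: none
Why: Hydrogenolysis of the benzyl ether on palladium; methyl and diaryl ethers are untouched, and the freed hydroxyl is the ring G nucleophile of the key step.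

Step 15
Reactants: 24 bromofluoroxylene (5-bromo-2-fluoro-1,3-dimethylbenzene)
Product: 25 tetrabromide (5-bromo-1,3-bis(dibromomethyl)-2-fluorobenzene)
Conditions: NBS (4.6 equiv), AIBN (cat.), PhCF3, 90 °C
Reagents that add atoms: N-bromosuccinimide O=C1CCC(=O)N1Br
Why: Wohl–Ziegler radical bromination; each benzylic methyl group is brominated twice, a third bromination is slow for steric reasons, and the aryl C–Br and C–F bonds are inert to bromine radicals.

Step 16
Reactants: 25 tetrabromide
Product: 26 linchpin (5-bromo-2-fluoroisophthalaldehyde)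
Conditions: AgNO3, MeCN–H2O, 60 °C, dark
Reagents that add atoms: water O
Why: Silver-assisted hydrolysis of the two benzylic gem-dibromides to formyl groups; the medium is neutral to acidic, so the fluoride, which becomes SNAr-active as the formyl groups appear, meets no basic nucleophile.

Step 17
Reactants: 23 rings G–K pentamer phenol; 26 linchpin (5-bromo-2-fluoroisophthalaldehyde); 11 rings A–E pentamer phenol
Product: 28 undecamer dialdehyde (ring F as the 2,6-diformyl ring; 26 methoxy groups on the other ten rings), via hexamer bromo dialdehyde 27 (not isolated)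
Conditions: 23 and 26 (1:1), K2CO3, DMSO, 4 Å MS, rt → 40 °C, Ar; then 11 (1.1 equiv), CuI (20 mol%), picolinic acid (40 mol%), K3PO4, 100 °C
Reagents that add atoms: none
Why: The phenoxide of 23 adds ipso to the fluorine of 26; the charge of the Meisenheimer intermediate is shared by both ortho formyl groups and fluoride then leaves, which is the familiar SNAr of ortho-formyl fluoroarenes with phenoxides and gives 27 near room temperature. The bromide of 26 is meta to both formyl groups, gains no such stabilisation and is untouched while no copper is present. Only then are 11, CuI, picolinic acid and K3PO4 added: the picolinate-bound phenoxide of 11 on monovalent copper inserts into the C–Br bond of 27, and C–O reductive elimination from the trivalent copper aryl forms the second ether, as in Ullmann-type etherification of ortho,ortho-disubstituted phenols. No ring is closed and no stereocentre is formed. The step needs site selectivity (ring G oxygen on C2 and ring E oxygen on C5 of ring F); this is secured by the different activation of the two halides, by the order of addition, and by a strict one-to-one ratio of 23 and 26 so that neither is left free when copper arrives. Exchange of the ring G aryloxide at C2 by the phenoxide of 11 is held back because an aryloxide is a far poorer SNAr leaving group than fluoride and because both C2 and the incoming phenoxide are doubly ortho-substituted. The two formyl groups make the bromide-bearing ring electron-poor, which helps the copper insertion, and a carboxylate ligand is chosen so that no carbon acid meets the aldehydes.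

Step 18
Reactants: 28 undecamer dialdehyde
Product: 30 undecamer ring F diol (hexacosamethyl ether of the target), via undecamer bis-formate 29 (not isolated)
Conditions: mCPBA (3 equiv), CH2Cl2, 0 °C → rt; aq. Na2S2O3/NaHCO3 wash; then K2CO3 (cat.), MeOH, rt
Reagents that add atoms: m-chloroperbenzoic acid OOC(=O)c1cccc(Cl)c1 (two oxygens)
Why: Double Baeyer–Villiger oxidation; each formyl group is ortho to the C2 aryloxy oxygen, which supports aryl migration, and the ring becomes richer after the first oxidation. Methanolysis of bis-formate 29 frees the two ring F hydroxyls.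

Step 19
Reactants: 30 undecamer ring F diol
Product: 31 target (octacosahydroxy undecamer CNP0245174.0)
Conditions: BBr3 (excess), CH2Cl2, −78 °C → rt; then H2O, 0 °C, Ar
Reagents that add atoms: none
Why: Lewis-acid dealkylation; boron binds each methoxy oxygen and bromide attacks the methyl carbon (SN2), whereas the sp2 carbons of the diaryl ethers cannot be attacked. Hydrolysis of the aryl borates under argon frees all 28 hydroxyls.

## Compound list

1 | 5-fluoro-1,2,3-trimethoxybenzene | COc1cc(F)cc(OC)c1OC | starting material
2 | 6-fluoro-2,3,4-trimethoxybenzaldehyde | COc1cc(F)c(C=O)c(OC)c1OC | intermediate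
3 | 4-bromo-2,6-dimethoxyphenol | COc1cc(Br)cc(OC)c1O | starting material
4 | 6-(4-bromo-2,6-dimethoxyphenoxy)-2,3,4-trimethoxybenzaldehyde | COc1cc(Oc2c(OC)cc(Br)cc2OC)c(C=O)c(OC)c1OC | intermediate
5 | 2,4,6-trimethoxyphenol | COc1cc(OC)c(O)c(OC)c1 | starting material
6 | rings A–C trimer aldehyde, 6-[2,6-dimethoxy-4-(2,4,6-trimethoxyphenoxy)phenoxy]-2,3,4-trimethoxybenzaldehyde | COc1cc(OC)c(Oc2cc(OC)c(Oc3cc(OC)c(OC)c(OC)c3C=O)c(OC)c2)c(OC)c1 | intermediate
7 | rings A–C trimer formate, 6-[2,6-dimethoxy-4-(2,4,6-trimethoxyphenoxy)phenoxy]-2,3,4-trimethoxyphenyl formate | COc1cc(OC)c(Oc2cc(OC)c(Oc3cc(OC)c(OC)c(OC)c3OC=O)c(OC)c2)c(OC)c1 | intermediate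
8 | rings A–C trimer phenol, 6-[2,6-dimethoxy-4-(2,4,6-trimethoxyphenoxy)phenoxy]-2,3,4-trimethoxyphenol | COc1cc(OC)c(Oc2cc(OC)c(Oc3cc(OC)c(OC)c(OC)c3O)c(OC)c2)c(OC)c1 | intermediate
9 | rings A–E pentamer aldehyde (formyl on ring E next to the D–E ether carbon, thirteen methoxy groups) | COc1cc(OC)c(Oc2cc(OC)c(Oc3cc(OC)c(OC)c(OC)c3Oc3cc(OC)c(Oc4cc(OC)c(OC)c(OC)c4C=O)c(OC)c3)c(OC)c2)c(OC)c1 | intermediate
10 | rings A–E pentamer formate (formate ester of 11) | COc1cc(OC)c(Oc2cc(OC)c(Oc3cc(OC)c(OC)c(OC)c3Oc3cc(OC)c(Oc4cc(OC)c(OC)c(OC)c4OC=O)c(OC)c3)c(OC)c2)c(OC)c1 | intermediate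
11 | rings A–E pentamer phenol (hydroxyl on ring E next to the D–E ether carbon, thirteen methoxy groups) | COc1cc(OC)c(Oc2cc(OC)c(Oc3cc(OC)c(OC)c(OC)c3Oc3cc(OC)c(Oc4cc(OC)c(OC)c(OC)c4O)c(OC)c3)c(OC)c2)c(OC)c1 | intermediate
12 | 3,4,5-trimethoxyphenol | COc1cc(O)cc(OC)c1OC | starting material
13 | 5-(benzyloxy)-1,2,3-trimethoxybenzene | COc1cc(OCc2ccccc2)cc(OC)c1OC | intermediate
14 | 6-(benzyloxy)-2,3,4-trimethoxybenzaldehyde | COc1cc(OCc2ccccc2)c(C=O)c(OC)c1OC | intermediate
15 | 6-(benzyloxy)-2,3,4-trimethoxyphenyl formate | COc1cc(OCc2ccccc2)c(OC=O)c(OC)c1OC | intermediate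
16 | 6-(benzyloxy)-2,3,4-trimethoxyphenol | COc1cc(OCc2ccccc2)c(O)c(OC)c1OC | intermediate
17 | rings G–I trimer aldehyde, 6-{4-[6-(benzyloxy)-2,3,4-trimethoxyphenoxy]-2,6-dimethoxyphenoxy}-2,3,4-trimethoxybenzaldehyde | COc1cc(OCc2ccccc2)c(Oc2cc(OC)c(Oc3cc(OC)c(OC)c(OC)c3C=O)c(OC)c2)c(OC)c1OC | intermediate
18 | rings G–I trimer formate (formate ester of 19) | COc1cc(OCc2ccccc2)c(Oc2cc(OC)c(Oc3cc(OC)c(OC)c(OC)c3OC=O)c(OC)c2)c(OC)c1OC | intermediate
19 | rings G–I trimer phenol, 6-{4-[6-(benzyloxy)-2,3,4-trimethoxyphenoxy]-2,6-dimethoxyphenoxy}-2,3,4-trimethoxyphenol | COc1cc(OCc2ccccc2)c(Oc2cc(OC)c(Oc3cc(OC)c(OC)c(OC)c3O)c(OC)c2)c(OC)c1OC | intermediate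
20 | (3,4,5-trimethoxyphenyl)boronic acid | COc1cc(B(O)O)cc(OC)c1OC | starting material
21 | 5-(4-bromo-2,6-dimethoxyphenoxy)-1,2,3-trimethoxybenzene | COc1cc(Oc2c(OC)cc(Br)cc2OC)cc(OC)c1OC | intermediate
22 | rings G–K pentamer benzyl ether (benzyloxy on ring G next to the G–H ether carbon, thirteen methoxy groups) | COc1cc(OCc2ccccc2)c(Oc2cc(OC)c(Oc3cc(OC)c(OC)c(OC)c3Oc3cc(OC)c(Oc4cc(OC)c(OC)c(OC)c4)c(OC)c3)c(OC)c2)c(OC)c1OC | intermediate
23 | rings G–K pentamer phenol (hydroxyl on ring G next to the G–H ether carbon, thirteen methoxy groups) | Oc1cc(OC)c(OC)c(OC)c1Oc1cc(OC)c(Oc2cc(OC)c(OC)c(OC)c2Oc2cc(OC)c(Oc3cc(OC)c(OC)c(OC)c3)c(OC)c2)c(OC)c1 | intermediate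
24 | 5-bromo-2-fluoro-1,3-dimethylbenzene | Cc1cc(Br)cc(C)c1F | starting material
25 | 5-bromo-1,3-bis(dibromomethyl)-2-fluorobenzene | BrC(Br)c1cc(Br)cc(C(Br)Br)c1F | intermediate
26 | 5-bromo-2-fluoroisophthalaldehyde | O=Cc1cc(Br)cc(C=O)c1F | intermediate
27 | hexamer bromo dialdehyde (5-bromo-2-aryloxyisophthalaldehyde, aryl being ring G of 23) | O=Cc1cc(Br)cc(C=O)c1Oc1cc(OC)c(OC)c(OC)c1Oc1cc(OC)c(Oc2cc(OC)c(OC)c(OC)c2Oc2cc(OC)c(Oc3cc(OC)c(OC)c(OC)c3)c(OC)c2)c(OC)c1 | intermediate
28 | undecamer dialdehyde (ring F as 2,6-diformyl ring, 26 methoxy groups) | COc1cc(OC)c(Oc2cc(OC)c(Oc3cc(OC)c(OC)c(OC)c3Oc3cc(OC)c(Oc4cc(OC)c(OC)c(OC)c4Oc4cc(C=O)c(Oc5cc(OC)c(OC)c(OC)c5Oc5cc(OC)c(Oc6cc(OC)c(OC)c(OC)c6Oc6cc(OC)c(Oc7cc(OC)c(OC)c(OC)c7)c(OC)c6)c(OC)c5)c(C=O)c4)c(OC)c3)c(OC)c2)c(OC)c1 | intermediate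
29 | undecamer bis-formate (ring F diformate, 26 methoxy groups) | COc1cc(OC)c(Oc2cc(OC)c(Oc3cc(OC)c(OC)c(OC)c3Oc3cc(OC)c(Oc4cc(OC)c(OC)c(OC)c4Oc4cc(OC=O)c(Oc5cc(OC)c(OC)c(OC)c5Oc5cc(OC)c(Oc6cc(OC)c(OC)c(OC)c6Oc6cc(OC)c(Oc7cc(OC)c(OC)c(OC)c7)c(OC)c6)c(OC)c5)c(OC=O)c4)c(OC)c3)c(OC)c2)c(OC)c1 | intermediate
30 | undecamer ring F diol (two free hydroxyls on ring F, 26 methoxy groups) | COc1cc(OC)c(Oc2cc(OC)c(Oc3cc(OC)c(OC)c(OC)c3Oc3cc(OC)c(Oc4cc(OC)c(OC)c(OC)c4Oc4cc(O)c(Oc5cc(OC)c(OC)c(OC)c5Oc5cc(OC)c(Oc6cc(OC)c(OC)c(OC)c6Oc6cc(OC)c(Oc7cc(OC)c(OC)c(OC)c7)c(OC)c6)c(OC)c5)c(O)c4)c(OC)c3)c(OC)c2)c(OC)c1 | intermediate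
31 | CNP0245174.0, octacosahydroxy undecamer (achiral) | Oc1cc(O)c(Oc2cc(O)c(Oc3cc(O)c(O)c(O)c3Oc3cc(O)c(Oc4cc(O)c(O)c(O)c4Oc4cc(O)c(Oc5cc(O)c(O)c(O)c5Oc5cc(O)c(Oc6cc(O)c(O)c(O)c6Oc6cc(O)c(Oc7cc(O)c(O)c(O)c7)c(O)c6)c(O)c5)c(O)c4)c(O)c3)c(O)c2)c(O)c1 | target

## Step count and least certain steps

Total step count: 19. Longest linear sequence: 10 steps (steps 7, 8, 9, 10, 11, 13, 14, 17, 18 and 19, from 12 to 31).

Step 17 (key step). The most likely failure is aryloxide exchange at C2 of ring F during the hot copper stage: the phenoxide of 11 displaces the ring G aryloxide, and the liberated 23 then couples at the bromide, so the two halves end up in the wrong order. The second risk is slow C–O formation at the very hindered phenoxide, with loss of bromide by reduction. The fallback sets out from 27, now isolated after the SNAr stage. Both formyl groups are converted into ethylene acetals (ethane-1,2-diol, TsOH, toluene, water removal) to give the hexamer bromide bis(1,3-dioxolane) F1, in which C2 is no longer activated. Coupling of F1 with 11 under the conditions of step 5 gives the undecamer bis(1,3-dioxolane) F2, and aqueous HCl in THF returns to the route at 28.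

Step 2. The C–F carbon of 2 is deactivated by the para methoxy group, so addition of the hindered phenoxide may be slow, and at the temperature then needed methyl ether cleavage by phenoxide or fluoride and aldehyde degradation may take over. The fallback sets out from 3. Purchasable 5-iodo-1,2,3-trimethoxybenzene F3 is formylated (POCl3, DMF) to 6-iodo-2,3,4-trimethoxybenzaldehyde F4, and F4 is coupled with 3 (CuI, picolinic acid, K3PO4, DMSO, 80 °C). The iodide ortho to the formyl group should insert into copper much faster than the bromide para to the phenoxide oxygen. The fallback returns at 4.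

Step 12. Divalent copper and air may oxidise the electron-rich phenol 3 (quinone formation with loss of bromine) faster than the doubly ortho-substituted phenoxide is arylated. The fallback sets out from 12 and 26 and uses the chemistry of the key step on a small scale. SNAr (K2CO3, DMSO, rt) gives 5-bromo-2-(3,4,5-trimethoxyphenoxy)isophthalaldehyde F5. Peracid oxidation gives 5-bromo-2-(3,4,5-trimethoxyphenoxy)-1,3-phenylene diformate F6, which is methanolysed in the same flask to 5-bromo-2-(3,4,5-trimethoxyphenoxy)benzene-1,3-diol F7. Methylation (MeI, K2CO3, acetone) returns at 21.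

Step 18. Aryl migration on ring F may be sluggish while the second formyl group still withdraws electrons, so hydride migration to carboxylic acids and peracid attack on the electron-rich outer rings, ring A first, may compete. The fallback sets out from 27 (isolated) and moves the oxidation to the hexamer, which contains no ring A and can be purified after each operation. mCPBA gives the hexamer bromide bis-formate F8, methanolysis gives the hexamer bromide diol F9, and methylation (MeI, K2CO3) gives the hexamer bromide dimethyl ether F10. Copper coupling of F10 with 11 under the conditions of step 5 gives the fully methylated undecamer F11, and BBr3 under the conditions of step 19 returns at 31.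

Step 19. Cleavage of 26 ethers may stall when partly dealkylated borates precipitate, and the pyrogallol-type rings may be oxidised by air during work-up and chromatography of the free polyphenol. The fallback sets out from 30. After the BBr3 treatment and aqueous quench under argon, the crude material is acetylated at once (Ac2O, pyridine) to the octacosaacetate F12, which is stable in air and can be purified on silica, with under-dealkylated material separated and resubmitted. Acidic methanolysis (HCl in MeOH from acetyl chloride, argon) then returns at 31.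

## Further compounds

F1 | step 17 | hexamer bromide bis(1,3-dioxolane) (27 with both formyl groups as ethylene acetals) | Brc1cc(C2OCCO2)c(Oc2cc(OC)c(OC)c(OC)c2Oc2cc(OC)c(Oc3cc(OC)c(OC)c(OC)c3Oc3cc(OC)c(Oc4cc(OC)c(OC)c(OC)c4)c(OC)c3)c(OC)c2)c(C2OCCO2)c1
F2 | step 17 | undecamer bis(1,3-dioxolane) (28 with both formyl groups as ethylene acetals) | COc1cc(OC)c(Oc2cc(OC)c(Oc3cc(OC)c(OC)c(OC)c3Oc3cc(OC)c(Oc4cc(OC)c(OC)c(OC)c4Oc4cc(C8OCCO8)c(Oc5cc(OC)c(OC)c(OC)c5Oc5cc(OC)c(Oc6cc(OC)c(OC)c(OC)c6Oc6cc(OC)c(Oc7cc(OC)c(OC)c(OC)c7)c(OC)c6)c(OC)c5)c(C8OCCO8)c4)c(OC)c3)c(OC)c2)c(OC)c1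
F3 | step 2 | 5-iodo-1,2,3-trimethoxybenzene | COc1cc(I)cc(OC)c1OC
F4 | step 2 | 6-iodo-2,3,4-trimethoxybenzaldehyde | COc1cc(I)c(C=O)c(OC)c1OC
F5 | step 12 | 5-bromo-2-(3,4,5-trimethoxyphenoxy)isophthalaldehyde | O=Cc1cc(Br)cc(C=O)c1Oc1cc(OC)c(OC)c(OC)c1
F6 | step 12 | 5-bromo-2-(3,4,5-trimethoxyphenoxy)-1,3-phenylene diformate | O=COc1cc(Br)cc(OC=O)c1Oc1cc(OC)c(OC)c(OC)c1
F7 | step 12 | 5-bromo-2-(3,4,5-trimethoxyphenoxy)benzene-1,3-diol | Oc1cc(Br)cc(O)c1Oc1cc(OC)c(OC)c(OC)c1
F8 | step 18 | hexamer bromide bis-formate (27 with both formyl groups as formate esters) | O=COc1cc(Br)cc(OC=O)c1Oc1cc(OC)c(OC)c(OC)c1Oc1cc(OC)c(Oc2cc(OC)c(OC)c(OC)c2Oc2cc(OC)c(Oc3cc(OC)c(OC)c(OC)c3)c(OC)c2)c(OC)c1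
F9 | step 18 | hexamer bromide diol (5-bromo-2-aryloxybenzene-1,3-diol, aryl being ring G of 23) | Oc1cc(Br)cc(O)c1Oc1cc(OC)c(OC)c(OC)c1Oc1cc(OC)c(Oc2cc(OC)c(OC)c(OC)c2Oc2cc(OC)c(Oc3cc(OC)c(OC)c(OC)c3)c(OC)c2)c(OC)c1
F10 | step 18 | hexamer bromide dimethyl ether (5-bromo-1,3-dimethoxy-2-aryloxybenzene, aryl being ring G of 23) | COc1cc(Br)cc(OC)c1Oc1cc(OC)c(OC)c(OC)c1Oc1cc(OC)c(Oc2cc(OC)c(OC)c(OC)c2Oc2cc(OC)c(Oc3cc(OC)c(OC)c(OC)c3)c(OC)c2)c(OC)c1
F11 | step 18 | fully methylated undecamer (octacosamethyl ether of the target) | COc1cc(OC)c(Oc2cc(OC)c(Oc3cc(OC)c(OC)c(OC)c3Oc3cc(OC)c(Oc4cc(OC)c(OC)c(OC)c4Oc4cc(OC)c(Oc5cc(OC)c(OC)c(OC)c5Oc5cc(OC)c(Oc6cc(OC)c(OC)c(OC)c6Oc6cc(OC)c(Oc7cc(OC)c(OC)c(OC)c7)c(OC)c6)c(OC)c5)c(OC)c4)c(OC)c3)c(OC)c2)c(OC)c1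
F12 | step 19 | octacosaacetate of the target | CC(=O)Oc1cc(OC(C)=O)c(Oc2cc(OC(C)=O)c(Oc3cc(OC(C)=O)c(OC(C)=O)c(OC(C)=O)c3Oc3cc(OC(C)=O)c(Oc4cc(OC(C)=O)c(OC(C)=O)c(OC(C)=O)c4Oc4cc(OC(C)=O)c(Oc5cc(OC(C)=O)c(OC(C)=O)c(OC(C)=O)c5Oc5cc(OC(C)=O)c(Oc6cc(OC(C)=O)c(OC(C)=O)c(OC(C)=O)c6Oc6cc(OC(C)=O)c(Oc7cc(OC(C)=O)c(OC(C)=O)c(OC(C)=O)c7)c(OC(C)=O)c6)c(OC(C)=O)c5)c(OC(C)=O)c4)c(OC(C)=O)c3)c(OC(C)=O)c2)c(OC(C)=O)c1
A1 | alternative 1 | dimethyl squarate (3,4-dimethoxycyclobut-3-ene-1,2-dione) | COC1=C(OC)C(=O)C1=O
A2 | alternative 1 | racemic 4-[(Z)-2-{2,6-dimethoxy-4-(2,4,6-trimethoxyphenoxy)phenoxy}ethenyl]-2,3,4-trimethoxycyclobut-2-en-1-one | COC1=C(OC)C(OC)(/C=C\Oc2c(OC)cc(Oc3c(OC)cc(OC)cc3OC)cc2OC)C1=O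
A3 | alternative 1 | rings A–C trimer phenol with free hydroxyl on ring C (same compound as 8) | COc1cc(OC)c(Oc2cc(OC)c(Oc3cc(OC)c(OC)c(OC)c3O)c(OC)c2)c(OC)c1
A4 | alternative 2 | icosaformyl undecamer (two formyl groups on each of rings A to J, eight methoxy groups) | COc1cc(C=O)c(Oc2cc(C=O)c(Oc3cc(C=O)c(OC)c(C=O)c3Oc3cc(C=O)c(Oc4cc(C=O)c(OC)c(C=O)c4Oc4cc(C=O)c(Oc5cc(C=O)c(OC)c(C=O)c5Oc5cc(C=O)c(Oc6cc(C=O)c(OC)c(C=O)c6Oc6cc(C=O)c(Oc7cc(OC)c(OC)c(OC)c7)c(C=O)c6)c(C=O)c5)c(C=O)c4)c(C=O)c3)c(C=O)c2)c(C=O)c1
A5 | alternative 2 | undecamer with twenty free hydroxyls and eight methyl ethers | COc1cc(O)c(Oc2cc(O)c(Oc3cc(O)c(OC)c(O)c3Oc3cc(O)c(Oc4cc(O)c(OC)c(O)c4Oc4cc(O)c(Oc5cc(O)c(OC)c(O)c5Oc5cc(O)c(Oc6cc(O)c(OC)c(O)c6Oc6cc(O)c(Oc7cc(OC)c(OC)c(OC)c7)c(O)c6)c(O)c5)c(O)c4)c(O)c3)c(O)c2)c(O)c1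
A6 | alternative 3 | rings A–E pentamer ethynyl ether (11 with its hydroxyl as an ethynyl ether) | COc1cc(OC)c(Oc2cc(OC)c(Oc3cc(OC)c(OC)c(OC)c3Oc3cc(OC)c(Oc4cc(OC)c(OC)c(OC)c4OC#C)c(OC)c3)c(OC)c2)c(OC)c1
A7 | alternative 3 | racemic 4-aryloxy-3-ethoxycyclobut-2-en-1-one (aryl being ring G of 23) | CCOC1=CC(=O)C1Oc1cc(OC)c(OC)c(OC)c1Oc1cc(OC)c(Oc2cc(OC)c(OC)c(OC)c2Oc2cc(OC)c(Oc3cc(OC)c(OC)c(OC)c3)c(OC)c2)c(OC)c1
A8 | alternative 3 | undecamer with ring F as free phenol and ethyl ether, all other hydroxyls methylated | COc1cc(OC)c(Oc2cc(OC)c(Oc3cc(OC)c(OC)c(OC)c3Oc3cc(OC)c(Oc4cc(OC)c(OC)c(OC)c4Oc4cc(O)c(Oc5cc(OC)c(OC)c(OC)c5Oc5cc(OC)c(Oc6cc(OC)c(OC)c(OC)c6Oc6cc(OC)c(Oc7cc(OC)c(OC)c(OC)c7)c(OC)c6)c(OC)c5)c(OCC)c4)c(OC)c3)c(OC)c2)c(OC)c1
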